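All runs come from a simulation for substances that don't exist.

Set the charge of coupling partner against the charge of starting material before reckoning any rate. I had to choose which of two flasks to charge, north-west or east, and they are identical but for the coupling partner.

| setting | elm | oak | north-west | east |
|---|---|---|---|---|
| starting material | 0.50 M | 0.50 M | 0.50 M | 0.50 M |
| coupling partner | 0.45 M | 0.81 M | 0.600 M | 0.300 M |
| protic impurity | 0.25 M | 0.25 M | 0.250 M | 0.250 M |
| catalyst | 0.80 mM | 0.80 mM | 0.80 mM | 0.80 mM |
| temperature | 0 °C | 11 °C | 5 °C | 5 °C |
| remark | run made earlier | run made earlier |  |  |
| time |  |  | 80 min | 80 min |

- elm (time / min: product / %, starting material / %): 5.00: 5.9, 8.6; 15.0: 19.5, 0.5; 25.0: 29.0, 0.2; 40.0: 40.1, 0; 60.0: 48.9, 0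
- oak (time / min: product / %, starting material / %): 12.0: 43.7, 0.4; 25.0: 64.8, 0.4; 30.0: 69.3, 0.4; 50.0: 80.1, 0.1; 60.0: 84.0, 0

(standard deviation of a reading: 0.3 percentage points)

1. the winner by amount of product, in percent of the starting material charged; "neither" if no more than 2 percentage points parts them (north-west / east / neither)
2. how much product is there at the end, in percent of the starting material charged: north-west
3. how much product is there at the end, in percent of the starting material charged: east

- what was read earlier has a scatter of 0.3 percentage points, one standard deviation

In elm, 0.5% of the starting material remained at 15.0 min with 19.5% product, so I took it that an intermediate stood between them and that product formed from it slowly. I counted one coupling partner per product. Then c(coupling partner) over c(starting material), as charged, is the partner ceiling, for east 60.0%, the most product its charge can pay for. Equal charges are the zero of that scale. East stood below them, so coupling partner was the limiting reagent for its product, though starting material could still be used up first by going to the intermediate. North-west, at 120%, stood above them, so the charge of starting material bounded its product instead. Elm's ceiling of 90.0% lay above its last product reading of 48.9%, and oak was charged with more coupling partner than starting material, so neither run tested the count; it was my assumption.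

The two flasks share temperature, catalyst and time. If product forms in proportion to c(coupling partner), I expected north-west to start twice as fast as east, with the higher ceiling as well. That needed no integral, and I would have charged north-west.

The forecast named north-west, with 72% for north-west (range 67% to 77%) and 43% for east (range 39% to 47%). Of east it said: “its partner caps it at 60%”.

North-west gave 72.9% and east 45.3%, so north-west won.

    2 coupling partner → homo dimer (k = 0.00420 M⁻¹ min⁻¹, Ea = 70.0 kJ mol⁻¹)
    starting material + catalyst → catalyst + intermediate (k = 870 M⁻¹ min⁻¹, Ea = 45.0 kJ mol⁻¹)
    starting material + protic impurity → quenched substrate (k = 0.0390 M⁻¹ min⁻¹, Ea = 72.0 kJ mol⁻¹)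
    coupling partner + catalyst + intermediate → catalyst + product (k = 73.0 M⁻² min⁻¹, Ea = 41.0 kJ mol⁻¹)
    (constants at 5 °C)

East ended at 75.5% of its partner ceiling, and the gap between the flasks is mainly the partner charge: east with north-west's charge gives 72.9% against 45.3%. The same count served a flask like east kept at 20 °C, where after 80.0 min 3.21% of the partner charge was left and the homo dimer stood at 0.0147 M. Two partners go into each homo dimer, so at that moment the dimer had lowered that flask's ceiling to 54.1%, and its product stood at 52.2%.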